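## The problem

Hanultarin is the mono-(E)-ferulate of (2R,3R)-2,3-bis(4-hydroxy-3-methoxybenzyl)butane-1,4-diol. It is an open-chain lignan ester with no ring to close: the three guaiacyl rings are bought, and the work lies in the four-carbon chain C1–C4. C2 and C3 are adjacent C–H stereocentres carrying only carbon substituents (a CH2O arm and an arylmethyl arm each). They cannot be set by addition to or reduction of a carbonyl group and must come from a stereospecific reaction at an sp2 carbon or at a carbon–metal bond. The diol core is C2-symmetric, and in an open chain one centre steers the other only weakly. The safest answer is therefore a single event that sets both centres across one π bond, with the relative configuration fixed by mechanism and the absolute configuration by a catalyst. The same symmetry makes the two primary hydroxyls homotopic: acylation at either gives the same compound and a later acyl shift would be degenerate, but only statistics separates mono- from di-acylation. The fragile groups are the three phenols, which must be masked through the organometallic and peroxide steps, and the cinnamate ester, whose E double bond forbids hydrogenolysis and whose acyl group forbids strong base, hydride and alcoholysis. Ester formation and phenol release therefore belong at the very end. The enabling feature is that C1 and C4 are one-carbon arms on C2 and C3. Removing them leaves ArCH2–CH=CH–CH2Ar, the E-configured self-metathesis dimer of eugenol, and syn addition of two boron atoms to that alkene gives exactly the required relative configuration, with each boron where a CH2OH group must grow.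

## Retrosynthesis

Hanultarin 14 is traced to its tris(methoxymethyl) ether 13 by cutting the three phenolic O–CH2 acetal bonds. Benzyl ethers are excluded because hydrogenolysis would saturate the cinnamate double bond. Acyl groups would not survive the organolithium step, and aryl silyl ethers are less secure towards the carbenoid and alkaline peroxide. The acetal is indifferent to all of these. No skeletal bond changes. The forward step must hydrolyse three aryl acetals without hydrolysing or transesterifying a primary alkyl cinnamate.

In 13 the acyl C–O bond is cut, giving the C2-symmetric diol 9 and the protected acid 12. Because the two hydroxyls of 9 are homotopic, no differentiating protecting group is needed. The neighbouring option, a core with two different oxygen functions from the start, would give up the symmetry that keeps the route short. The precursor loses a third of its atoms. The forward reaction has only to stop at one acylation, which is a matter of stoichiometry and recycling.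

Acid 12 goes back to ferulic acid 10 through the doubly alkylated compound 11. Both the phenol and carboxyl O–CH2 bonds are cut, because alkylating both and then saponifying the labile ester is simpler than selective phenol alkylation. The forward step asks only that the acylal-type ester hydrolyse much faster than the aryl acetal, which it does in base.

The two C–O bonds of 9 are cut to the C–B bonds of the 1,4-bis(boronate) 8. Oxidation of a primary C–B bond is dependable and touches neither stereocentre, so the oxygen atoms can be postponed until all carbon–carbon bonds are in place.

In 8 the C1–C2 and C3–C4 bonds are cut. This removes the two methylene carbons and leaves the vicinal bis(boronate) 6, which reaches 8 through the bis(ate) complex 7. Cutting the benzyl–core bonds or the central C2–C3 bond would leave two stereocentres to be made in separate events. This cut alone reduces the stereochemical problem to one addition across one alkene, and the precursor has lost both arms and is a simple 1,2-difunctionalised butane. The forward reaction must insert one carbon into each C–B bond with retention, do so twice in a crowded vicinal system, and not insert a third time.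

The two C–B bonds of 6 are cut to the E-alkene 3 and the diboron reagent 4, with the bis(catecholboronate) 5 as the primary adduct. A concerted syn addition to an E-alkene can only give the like (R,R or S,S) pair, so the relative configuration is not a variable and the catalyst has only to choose a face. The precursor is achiral. The forward reaction needs an enantioselective diboration that accepts an E-1,2-dialkylalkene, followed by ligand exchange on boron to the more robust pinacol ester.

Alkene 3 is the bis(methoxymethyl) ether of bisphenol 2, and the central double bond of 2 is cut to two molecules of eugenol 1. Metathesis is placed before protection because the free bisphenol 2 is expected to crystallise, which gives a means of removing the Z isomer. Any Z isomer carried forward would end as the meso series.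

## Roads not taken

Alternative 1: The cut is at the two aryl–CH2 bonds. In the forward direction two equivalents of [3-methoxy-4-(methoxymethoxy)phenyl]boronic acid A2 add to the methylene carbons of dimethyl 2,3-dimethylenesuccinate A1. The catalyst is [Rh(cod)2]PF6 with an axially chiral bisphosphine, a phenol protonates each rhodium enolate, and the product is dimethyl (2R,3R)-2,3-bis[3-methoxy-4-(methoxymethoxy)benzyl]succinate A3; hydride reduction of A3 would give diol 9. The road is highly convergent, catalytic in the chiral element, already at a convenient oxidation level, and free of cryogenic organolithium chemistry. In step count to 9 it is at least as good as the chosen plan, and this is a real advantage. Its weak points are mechanistic. The two stereocentres are set in two separate protonations, so the second must be catalyst-controlled against the bias of the first centre, and the meso diester is a possible product. After the first aryl transfer the metal sits on a carbon that is both α to an ester and allylic to the second acrylate unit. Protonation at the far methylene carbon would give a tetrasubstituted alkene that cannot take the second aryl group. A1 is also a cross-conjugated diene prone to dimerise. The chosen plan sets against the shorter count a relative configuration fixed by one concerted syn addition and precedent for each step on its own substrate class.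

Alternative 2: The cut is at both benzyl-to-core bonds on a chiral template. The lithiated dithiane A5, 2-[3-methoxy-4-(methoxymethoxy)phenyl]-1,3-dithiane, adds to C4 of (5R)-5-menthyloxy-2(5H)-furanone A4 anti to the acetal oxygen. The enolate is then trapped by 3-methoxy-4-(methoxymethoxy)benzyl bromide A6 anti to the new substituent, giving the all-trans lactone A7. Nickel-mediated desulfurisation and hydride reduction of lactone and acetal carbons would lead to diol 9. This road is the strongest in stereochemical certainty: both centres are set by substrate control on a rigid five-membered ring, diastereomers can be removed by crystallisation, and enantiopurity comes from the auxiliary, not from a catalytic selectivity. In that respect it is better than the chosen plan. Its weak points are length and waste. A5 and A6 must each be made, the auxiliary and the dithiane are stoichiometric, the desulfurisation needs a large excess of nickel, and the symmetry of the target is ignored because the two identical halves are introduced by two different reactions. The chosen plan offers roughly half the step count to 9, a catalytic source of chirality and a renewable C10 building block used twice. It pays by having to prove the enantioselectivity of one catalytic step.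

Alternative 3: The cut is at the C1–O and C4–O bonds together with the C2–H and C3–H bonds. 2,3-Bis[3-methoxy-4-(methoxymethoxy)benzyl]buta-1,3-diene A8 would undergo two 1,2-hydroborations with a dialkoxyborane under a chiral cobalt hydride catalyst (CoCl2 with an iminopyridine–oxazoline ligand, activated by NaBHEt3). Oxidative work-up would give diol A9, which is the same compound as 9. The road is attractive on paper: an earth-abundant metal, oxygen placed directly on C1 and C4, and both stereocentres from the catalyst in one operation. If it worked it would be the shortest route to the diol. The precedent for this catalysis, however, rests on 1,1-disubstituted alkenes in which an aryl group on the double bond differentiates the two faces. In A8 each alkene carries two alkyl-type substituents and is part of a conjugated diene. Metal hydrides add to such dienes through allylmetal intermediates, so 1,4-hydroboration to an allylboronate competes with the 1,2-mode. The second hydroboration is a matched or mismatched event next to the first stereocentre, so the meso diol can form. A8 is not commercial and would require a twofold SN2′ benzylation with a benzylic organometallic that is prone to homocoupling. The chosen plan is no shorter, but its stereo-determining step is an established reaction on E-1,2-dialkylalkenes, and its relative configuration cannot go wrong.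

Key step: step 4

Assumption: with Rh(acac)(nbd), (S)-Quinap is taken to give the (2R,3R) bis(boronate) from this E-1,2-dialkylalkene. The sense of induction is to be confirmed by the sign of rotation of diol 9 after acetal removal; the (R)-ligand would be used in the same way if the sense proves opposite.

## Route

Step 1
Reactants: 1 eugenol (4-allyl-2-methoxyphenol), two molecules
Product: 2 (E)-4,4'-(but-2-ene-1,4-diyl)bis(2-methoxyphenol)
Conditions: second-generation Grubbs catalyst RuCl2(=CHPh)(PCy3)(H2IMes) (1 mol%), 1,4-benzoquinone (10 mol%), CH2Cl2, 40 °C, argon sweep; recrystallisation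
Reagents that add atoms: none
Why: Olefin self-metathesis of a terminal allylarene, driven by loss of ethylene; secondary metathesis should equilibrate the product towards the E isomer, benzoquinone suppresses ruthenium hydride double-bond migration, and recrystallisation of the bisphenol is intended to remove residual Z isomer, which would otherwise lead to the meso series.

Step 2
Reactants: 2 (E)-4,4'-(but-2-ene-1,4-diyl)bis(2-methoxyphenol)
Product: 3 (E)-1,4-bis[3-methoxy-4-(methoxymethoxy)phenyl]but-2-ene
Conditions: MOMCl (2.6 equiv), i-Pr2NEt (3.5 equiv), CH2Cl2, 0 °C to rt
Reagents that add atoms: chloromethyl methyl ether, COCCl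
Why: O-Alkylation of both phenols (methoxymethyl ether formation); the resulting acetals are inert to the diboron reagent, to organolithium at low temperature and to alkaline peroxide, and the alkene is untouched.

Step 3
Reactants: 3 (E)-1,4-bis[3-methoxy-4-(methoxymethoxy)phenyl]but-2-ene; 4 bis(catecholato)diboron
Product: 6 2,2'-{(2R,3R)-1,4-bis[3-methoxy-4-(methoxymethoxy)phenyl]butane-2,3-diyl}bis(4,4,5,5-tetramethyl-1,3,2-dioxaborolane), via bis(catecholboronate) 5 (not isolated)
Conditions: Rh(acac)(nbd) (5 mol%), (S)-Quinap (5 mol%), 4 (1.2 equiv), THF, rt; then pinacol (4 equiv), rt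
Reagents that add atoms: pinacol (2,3-dimethylbutane-2,3-diol), CC(C)(O)C(C)(C)O
Why: Rhodium-catalysed enantioselective syn-1,2-diboration of an E-1,2-dialkylalkene: oxidative addition of the B–B bond to monovalent rhodium, alkene insertion and C–B reductive elimination place both borons on one face, so the E geometry fixes the like relative configuration and the P,N-ligand selects the face that gives (2R,3R); transesterification with pinacol then gives the chromatographically stable bis(pinacolboronate).

Step 4
Reactants: 6 2,2'-{(2R,3R)-1,4-bis[3-methoxy-4-(methoxymethoxy)phenyl]butane-2,3-diyl}bis(4,4,5,5-tetramethyl-1,3,2-dioxaborolane)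
Product: 8 2,2'-{(2R,3R)-2,3-bis[3-methoxy-4-(methoxymethoxy)benzyl]butane-1,4-diyl}bis(4,4,5,5-tetramethyl-1,3,2-dioxaborolane), via dilithium bis(chloromethyl)borate complex 7 (not isolated)
Conditions: BrCH2Cl (6 equiv), n-BuLi (5 equiv, added dropwise), THF, −78 °C, 1 h; then warm to rt, 12 h
Reagents that add atoms: bromochloromethane, ClCBr (delivered as chloromethyllithium, [Li]CCl)
Why: Twofold Matteson homologation. n-BuLi undergoes bromine–lithium exchange with BrCH2Cl faster than it attacks boron, and the chloromethyllithium so formed is captured at −78 °C by each trigonal boron of 6 to give the bis(ate) complex 7. On warming, each secondary alkyl group migrates from boron to the carbenoid carbon anti-periplanar to the departing chloride (a 1,2-metallate shift), so the C1–C2 and C3–C4 bonds form with retention at C2 and C3 and inversion only at the achiral CH2 carbon. No ring closes and no stereocentre is created; the (2R,3R) configuration laid down in step 3 is carried through by the stereospecificity of the shift. The closest known reaction type is the chloromethyllithium homologation of secondary alkyl pinacolboronates, including vicinal bis(boronates) from alkene diboration that are oxidised to 1,4-diols. The selectivity needed is double insertion without a third: the carbenoid decomposes well below the temperature at which 7 rearranges, so the primary boronate 8 meets no reagent, and an excess of carbenoid at −78 °C should bring both borons to the ate stage before either migrates. The acetals, the aryl ethers and the benzylic positions should be left alone because the butyllithium is consumed by the exchange as it is added.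

Step 5
Reactants: 8 2,2'-{(2R,3R)-2,3-bis[3-methoxy-4-(methoxymethoxy)benzyl]butane-1,4-diyl}bis(4,4,5,5-tetramethyl-1,3,2-dioxaborolane)
Product: 9 (2R,3R)-2,3-bis[3-methoxy-4-(methoxymethoxy)benzyl]butane-1,4-diol
Conditions: 30% aq. H2O2, 3 M aq. NaOH, THF, 0 °C to rt
Reagents that add atoms: hydrogen peroxide, OO
Why: Oxidation of both primary C–B bonds by hydroperoxide (1,2-shift of carbon from boron to oxygen); the migrating carbons are CH2 groups, so no stereocentre is involved, and the acetal-protected, aldehyde-free arenes are inert to alkaline peroxide.

Step 6
Reactants: 10 ferulic acid [(E)-3-(4-hydroxy-3-methoxyphenyl)prop-2-enoic acid]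
Product: 12 (E)-3-[3-methoxy-4-(methoxymethoxy)phenyl]prop-2-enoic acid, via methoxymethyl ester 11 (not isolated)
Conditions: MOMCl (2.4 equiv), i-Pr2NEt (3 equiv), CH2Cl2, 0 °C to rt; then 1 M aq. LiOH, THF/MeOH, rt; 1 M HCl to pH 3–4 at 0 °C
Reagents that add atoms: chloromethyl methyl ether, COCCl; lithium hydroxide (aqueous), [Li+].[OH-]
Why: O-Alkylation of both phenol and carboxylate, then selective saponification of the acylal-type methoxymethyl ester, which hydroxide cleaves while the aryl acetal is stable to base; the E double bond is unaffected.

Step 7
Reactants: 9 (2R,3R)-2,3-bis[3-methoxy-4-(methoxymethoxy)benzyl]butane-1,4-diol; 12 (E)-3-[3-methoxy-4-(methoxymethoxy)phenyl]prop-2-enoic acid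
Product: 13 (2R,3R)-4-hydroxy-2,3-bis[3-methoxy-4-(methoxymethoxy)benzyl]butyl (E)-3-[3-methoxy-4-(methoxymethoxy)phenyl]prop-2-enoate
Conditions: 9 (2 equiv), 12 (1 equiv, added slowly), EDC·HCl (1.2 equiv), DMAP (0.1 equiv), CH2Cl2, 0 °C to rt; unreacted 9 recovered and recycled
Reagents that add atoms: none
Why: Steglich esterification; the two hydroxyls of 9 are homotopic, so any single acylation gives the same compound, an excess of diol with slow addition of the acid biases the statistics towards the monoester, and any diester can be saponified back to 9 and 12.

Step 8
Reactants: 13 (2R,3R)-4-hydroxy-2,3-bis[3-methoxy-4-(methoxymethoxy)benzyl]butyl (E)-3-[3-methoxy-4-(methoxymethoxy)phenyl]prop-2-enoate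
Product: 14 hanultarin [(2R,3R)-4-hydroxy-2,3-bis(4-hydroxy-3-methoxybenzyl)butyl (E)-3-(4-hydroxy-3-methoxyphenyl)prop-2-enoate]
Conditions: 2 M aq. HCl, THF, 40 °C, dilute
Reagents that add atoms: none
Why: Acid-catalysed hydrolysis of three aryl methoxymethyl acetals; the aqueous, alcohol-free medium excludes transesterification, a conjugated primary ester should hydrolyse far more slowly than the acetals under these conditions, dilution limits reaction of released formaldehyde with the electron-rich rings, and an acyl shift between the two primary oxygens would be degenerate.

## Compound list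

1 | eugenol (4-allyl-2-methoxyphenol) | C=CCc1ccc(O)c(OC)c1 | starting material
2 | (E)-4,4'-(but-2-ene-1,4-diyl)bis(2-methoxyphenol) | COc1cc(C/C=C/Cc2ccc(O)c(OC)c2)ccc1O | intermediate
3 | (E)-1,4-bis[3-methoxy-4-(methoxymethoxy)phenyl]but-2-ene | COCOc1ccc(C/C=C/Cc2ccc(OCOC)c(OC)c2)cc1OC | intermediate
4 | bis(catecholato)diboron | c1ccc2c(c1)OB(O2)B1Oc2ccccc2O1 | starting material
5 | 2,2'-{(2R,3R)-1,4-bis[3-methoxy-4-(methoxymethoxy)phenyl]butane-2,3-diyl}bis(1,3,2-benzodioxaborole) | c1ccc2c(c1)OB(O2)[C@H](Cc1ccc(OCOC)c(OC)c1)[C@H](B1Oc2ccccc2O1)Cc1ccc(OCOC)c(OC)c1 | intermediate
6 | 2,2'-{(2R,3R)-1,4-bis[3-methoxy-4-(methoxymethoxy)phenyl]butane-2,3-diyl}bis(4,4,5,5-tetramethyl-1,3,2-dioxaborolane) | CC1(C)OB(OC1(C)C)[C@H](Cc2ccc(OCOC)c(OC)c2)[C@H](B2OC(C)(C)C(C)(C)O2)Cc2ccc(OCOC)c(OC)c2 | intermediate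
7 | dilithium bis[(chloromethyl)(pinacolato)borate] complex of 6, (2R,3R) | [Li+].[Li+].ClC[B-]1(OC(C)(C)C(C)(C)O1)[C@H](Cc1ccc(OCOC)c(OC)c1)[C@H]([B-]1(CCl)OC(C)(C)C(C)(C)O1)Cc1ccc(OCOC)c(OC)c1 | intermediate
8 | 2,2'-{(2R,3R)-2,3-bis[3-methoxy-4-(methoxymethoxy)benzyl]butane-1,4-diyl}bis(4,4,5,5-tetramethyl-1,3,2-dioxaborolane) | CC1(C)OB(OC1(C)C)C[C@H](Cc2ccc(OCOC)c(OC)c2)[C@H](CB2OC(C)(C)C(C)(C)O2)Cc2ccc(OCOC)c(OC)c2 | intermediate
9 | (2R,3R)-2,3-bis[3-methoxy-4-(methoxymethoxy)benzyl]butane-1,4-diol | OC[C@H](Cc1ccc(OCOC)c(OC)c1)[C@H](CO)Cc1ccc(OCOC)c(OC)c1 | intermediate
10 | ferulic acid | COc1cc(/C=C/C(=O)O)ccc1O | starting material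
11 | methoxymethyl (E)-3-[3-methoxy-4-(methoxymethoxy)phenyl]prop-2-enoate | COCOC(=O)/C=C/c1ccc(OCOC)c(OC)c1 | intermediate
12 | (E)-3-[3-methoxy-4-(methoxymethoxy)phenyl]prop-2-enoic acid | COCOc1ccc(/C=C/C(=O)O)cc1OC | intermediate
13 | (2R,3R)-4-hydroxy-2,3-bis[3-methoxy-4-(methoxymethoxy)benzyl]butyl (E)-3-[3-methoxy-4-(methoxymethoxy)phenyl]prop-2-enoate | COCOc1ccc(/C=C/C(=O)OC[C@H](Cc2ccc(OCOC)c(OC)c2)[C@H](CO)Cc2ccc(OCOC)c(OC)c2)cc1OC | intermediate
14 | hanultarin | COc1cc(/C=C/C(=O)OC[C@H](Cc2ccc(O)c(OC)c2)[C@H](CO)Cc2ccc(O)c(OC)c2)ccc1O | target

## Step count and risks

Total step count: 8. Longest linear sequence: 7 steps (steps 1, 2, 3, 4, 5, 7 and 8 from eugenol); step 6 is a one-step side branch.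

Step 4 (key step). The most likely failure is incomplete formation of the second ate complex: the second boron is flanked by a borate and a benzyl group, and the carbenoid lives only briefly at −78 °C. This would leave singly homologated material. Competing attack of butyllithium on boron and oxygen migration in the crowded ate complex are lesser risks. Fallback: setting out from 6, twofold Zweifel olefination (CH2=CHMgBr in excess, THF; then I2 and NaOMe in MeOH, −78 °C to rt) would replace each C–B bond by a C–vinyl bond with retention. The nucleophile is thermally stable and can be pushed at higher temperature. The product is (3S,4S)-3,4-bis[3-methoxy-4-(methoxymethoxy)benzyl]hexa-1,5-diene F1 (the descriptor changes only through the priority rules). Lemieux–Johnson cleavage (K2OsO4·2H2O cat., NaIO4, 2,6-lutidine, dioxane/H2O) would give (2R,3R)-2,3-bis[3-methoxy-4-(methoxymethoxy)benzyl]butanedial F2, which is reduced at once with NaBH4 to limit epimerisation. The fallback comes back to the route at 9 and bypasses 8.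

Step 3. Two things may go wrong. The enantioselectivity may erode on this bis-benzylic alkene. β-Hydride elimination from the β-borylalkylrhodium intermediate may also intervene, because the benzylic C–H bonds make migration of the double bond towards the arene easy; this would divert material to alkenylboronates and hydroboration products. Fallback: setting out from 12, hydrogenation (H2, Pd/C, EtOAc) would give 3-[3-methoxy-4-(methoxymethoxy)phenyl]propanoic acid F3. Mixed-anhydride acylation (pivaloyl chloride, Et3N, THF; then the lithium salt of (S)-4-isopropyloxazolidin-2-one) would give (S)-4-isopropyl-3-{3-[3-methoxy-4-(methoxymethoxy)phenyl]propanoyl}oxazolidin-2-one F4. Oxidative homocoupling of its lithium enolate (LDA, THF, −78 °C; then PhI(OAc)2) should join the two α-carbons on the enolate face away from the isopropyl group. The product would be (4S,4'S)-3,3'-{(2R,3R)-2,3-bis[3-methoxy-4-(methoxymethoxy)benzyl]butanedioyl}bis(4-isopropyloxazolidin-2-one) F5. Reduction with LiBH4 (THF/H2O) would release the auxiliary and return the route at 9, bypassing steps 3 to 5.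

Step 7. The concern is over-acylation to the diester together with incomplete conversion of the acid, so that throughput depends on recycling. Fallback: setting out from 9, the symmetry would be broken by silylation instead. Monodeprotonation with NaH (1 equiv, THF) and addition of TBSCl (1 equiv) would give (2R,3R)-4-[(tert-butyldimethylsilyl)oxy]-2,3-bis[3-methoxy-4-(methoxymethoxy)benzyl]butan-1-ol F6. Its one free hydroxyl is then esterified completely with 12 (EDC·HCl, DMAP, CH2Cl2), giving the silyl ether F7 of ester 13, namely (2R,3R)-4-[(tert-butyldimethylsilyl)oxy]-2,3-bis[3-methoxy-4-(methoxymethoxy)benzyl]butyl (E)-3-[3-methoxy-4-(methoxymethoxy)phenyl]prop-2-enoate F7. Treatment with 2 M aq. HCl in THF would remove the silyl ether and the three acetals together and return the route at 14, bypassing 13.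

## Further compounds

F1 | step 4 | (3S,4S)-3,4-bis[3-methoxy-4-(methoxymethoxy)benzyl]hexa-1,5-diene | C=C[C@H](Cc1ccc(OCOC)c(OC)c1)[C@H](C=C)Cc1ccc(OCOC)c(OC)c1
F2 | step 4 | (2R,3R)-2,3-bis[3-methoxy-4-(methoxymethoxy)benzyl]butanedial | O=C[C@H](Cc1ccc(OCOC)c(OC)c1)[C@H](C=O)Cc1ccc(OCOC)c(OC)c1
F3 | step 3 | 3-[3-methoxy-4-(methoxymethoxy)phenyl]propanoic acid | COCOc1ccc(CCC(=O)O)cc1OC
F4 | step 3 | (S)-4-isopropyl-3-{3-[3-methoxy-4-(methoxymethoxy)phenyl]propanoyl}oxazolidin-2-one | COCOc1ccc(CCC(=O)N2[C@@H](C(C)C)COC2=O)cc1OC
F5 | step 3 | (4S,4'S)-3,3'-{(2R,3R)-2,3-bis[3-methoxy-4-(methoxymethoxy)benzyl]butanedioyl}bis(4-isopropyloxazolidin-2-one) | CC(C)[C@H]1COC(=O)N1C(=O)[C@H](Cc1ccc(OCOC)c(OC)c1)[C@H](C(=O)N1[C@@H](C(C)C)COC1=O)Cc1ccc(OCOC)c(OC)c1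
F6 | step 7 | (2R,3R)-4-[(tert-butyldimethylsilyl)oxy]-2,3-bis[3-methoxy-4-(methoxymethoxy)benzyl]butan-1-ol | CC(C)(C)[Si](C)(C)OC[C@H](Cc1ccc(OCOC)c(OC)c1)[C@H](CO)Cc1ccc(OCOC)c(OC)c1
F7 | step 7 | (2R,3R)-4-[(tert-butyldimethylsilyl)oxy]-2,3-bis[3-methoxy-4-(methoxymethoxy)benzyl]butyl (E)-3-[3-methoxy-4-(methoxymethoxy)phenyl]prop-2-enoate | COCOc1ccc(/C=C/C(=O)OC[C@H](Cc2ccc(OCOC)c(OC)c2)[C@H](CO[Si](C)(C)C(C)(C)C)Cc2ccc(OCOC)c(OC)c2)cc1OC
A1 | alternative 1 | dimethyl 2,3-dimethylenesuccinate | COC(=O)C(=C)C(=C)C(=O)OC
A2 | alternative 1 | [3-methoxy-4-(methoxymethoxy)phenyl]boronic acid | COCOc1ccc(B(O)O)cc1OC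
A3 | alternative 1 | dimethyl (2R,3R)-2,3-bis[3-methoxy-4-(methoxymethoxy)benzyl]succinate | COC(=O)[C@H](Cc1ccc(OCOC)c(OC)c1)[C@H](C(=O)OC)Cc1ccc(OCOC)c(OC)c1
A4 | alternative 2 | (5R)-5-[(1R,2S,5R)-menthyloxy]-2(5H)-furanone | C[C@@H]1CC[C@H]([C@@H](C1)O[C@@H]1OC(=O)C=C1)C(C)C
A5 | alternative 2 | 2-[3-methoxy-4-(methoxymethoxy)phenyl]-1,3-dithiane | COCOc1ccc(C2SCCCS2)cc1OC
A6 | alternative 2 | 3-methoxy-4-(methoxymethoxy)benzyl bromide | COCOc1ccc(CBr)cc1OC
A7 | alternative 2 | all-trans 3-[3-methoxy-4-(methoxymethoxy)benzyl]-4-{2-[3-methoxy-4-(methoxymethoxy)phenyl]-1,3-dithian-2-yl}-5-[(1R,2S,5R)-menthyloxy]dihydrofuran-2(3H)-one | C[C@@H]1CC[C@H]([C@@H](C1)O[C@@H]1OC(=O)[C@H](Cc2ccc(OCOC)c(OC)c2)[C@H]1C1(c2ccc(OCOC)c(OC)c2)SCCCS1)C(C)C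
A8 | alternative 3 | 2,3-bis[3-methoxy-4-(methoxymethoxy)benzyl]buta-1,3-diene | C=C(Cc1ccc(OCOC)c(OC)c1)C(=C)Cc1ccc(OCOC)c(OC)c1
A9 | alternative 3 | (2R,3R)-2,3-bis[3-methoxy-4-(methoxymethoxy)benzyl]butane-1,4-diol | OC[C@H](Cc1ccc(OCOC)c(OC)c1)[C@H](CO)Cc1ccc(OCOC)c(OC)c1
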